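## Structural features

The target (C48H34O28) is an achiral, linear chain of eight benzene rings, A to H, joined only by seven diaryl ether oxygens and carrying twenty-one free phenolic hydroxyls; there is no stereocentre and no ring-to-ring carbon–carbon bond. Ring A is a 2,4,6-trihydroxyphenyl cap and ring H a 3,4,5-trihydroxyphenyl cap. Rings B, D and F are 3,5-dihydroxy-1,4-phenylene units whose C4 ether oxygen lies between two hydroxyls, and rings C, E and G are penta-oxygenated (ether oxygens on the neighbouring carbons C1 and C2, hydroxyls on C3, C4 and C5, one hydrogen on C6), so the dimer B–C recurs as D–E and F–G. The free polyphenol is the fragile element: pyrogallol- and hydroxyquinol-type rings are oxidised to quinones by air as soon as base is present and are strongly C-nucleophilic, so every hydroxyl must stay masked until a last, neutral, reductive step. The real difficulty is the ether between a B-type and a C-type ring: its oxygen is flanked by two ortho oxygens on ring B and is bound to a ring C carbon that itself sits next to another ether, and no position of the electron-rich ring C is activated for SNAr. The key step exploits the oxygen pattern of ring C: C2, C3, C4 and C5 with their four oxygens (C2 and C5 para to one another) map onto the four carbons of a squarate, while C1 with its ether oxygen and C6–H come from a 2-aryloxyvinyl group that is bound to the hindered ring B oxygen before ring C exists.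

## Logic of the disconnections

49 ⇐ 48 ⇐ 47. The eighteen benzylic C–O bonds are cut, then the three Si–O bonds. The polyphenol cannot survive base, copper or oxidants, so it is released last. Every earlier intermediate is then a neutral poly-ether that can be chromatographed. The forward steps must be buffered fluoride on the still benzylated chain, then hydrogenolysis with exclusion of air.

47 ⇐ 46 + 13. The ring G C2–O to ring H C1 bond is cut. The oxygen is hindered but the bromide carbon of 13 has two ortho hydrogens, so the hindrance sits on one partner only. The cap becomes a small building block. The coupling must leave three aryl silyl ethers intact.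

46 ⇐ 43 ⇐ 42 ⇐ 39 + 15, 39 ⇐ 38 + 18, 38 ⇐ 37 ⇐ 36 + 12; likewise 36 ⇐ 33 ⇐ 32 ⇐ 29 + 15, 29 ⇐ 28 + 18, 28 ⇐ 27 ⇐ 26 + 12. Rings G and E are taken apart exactly as ring C below, and rings F and D are detached at their C1–O bond as the bromide 12. The three B–C type dimers are identical, so one validated six-step cycle serves three times. A union of 26 with a preformed D-to-H halide was weighed and set aside. It needs the same number of operations, a ring D halogen that survives n-BuLi (a chloride), and a late coupling of two large hindered partners. In the linear iteration every etherification uses a small bromide in excess.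

26 ⇐ 23 (key cut). The ring C C1–C2 bond is opened by retro-electrocyclisation and the ring is folded back to a cyclobutenone. This removes a penta-oxygenated arene and its hindered ether in one move and leaves a squarate adduct. The forward step needs inward rotation of the vinyl group on ring opening and a silyl group on the carbinol oxygen, so that the two para oxygens of ring C emerge differentiated.

23 ⇐ 22 ⇐ 19 + 15. The alkene is traced to an alkyne, and the bond between the carbinol carbon and the alkyne to an acetylide addition to 15. An aryloxyacetylide is a stable sp nucleophile. A 2-aryloxyvinyl-lithium of (E) geometry has lithium anti to the aryloxy group and would be expected to expel phenoxide. The forward demand is a syn semi-hydrogenation that spares benzyl ethers.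

19 ⇐ 17 + 18. The vinyl ether C–O bond at the hindered ring B oxygen is cut. In the forward sense the phenoxide attacks an sp carbon, so the two flanking benzyloxy groups do not matter.

17 ⇐ 16 ⇐ 5 + 12. The ring A oxygen to ring B C1 bond is cut. The ring B C4 oxygen travels as an allyl ether, orthogonal to benzyl and silyl. The forward step is a copper etherification of a di-ortho-substituted phenol with an unhindered bromide.

5 ⇐ 3 ⇐ 1; 12 and 13 ⇐ 11 ⇐ 10 ⇐ 8 ⇐ 6 + 7; 15 ⇐ 14. The phenolic oxygens of 5 and 10 come from formyl groups by aryl migration to oxygen, which avoids organolithium chemistry next to benzyl ethers. The formyl carbon of 3 is cut from a ring carbon of 1, in which the three benzyl ethers of ring A are already in place. No phloroglucinol then has to be O-benzylated three times in competition with C-benzylation. The forward step needs a carbon electrophile that substitutes the ring once and spares benzyl ethers. Bromine enters 10 para to the free hydroxyl. 1, 6, 7, 14 and 18 are commercial.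

## Other disconnections considered

Alternative 1: The cut removes both ether bonds of ring B at once (ring B C1–O toward ring A and ring B C4–O toward ring C). Forward, ring B would be the cationic cyclopentadienyl complex of divalent ruthenium A2, whose two chlorides differ in hindrance. The phenoxide of 5 should displace the open chloride first and the phenoxide of the C-to-H hexamer phenol A3 the chloride between the two methoxy groups second, in one pot, to give A1; photolysis would then free the arene.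
- In its favour: π-complexation makes an electron-rich chloroarene electrophilic near room temperature, two ether bonds form in one operation, and sterics programme the order of attack.
- Where it is better: it is far more convergent than the chosen plan, and it forms the A–B bond more mildly than the copper coupling at 110 °C.
- Against it here: ring B must travel as a dimethyl ether (A1), which hydrogenolysis does not remove, so a demethylation has to be added on an octamer full of benzyl ethers. The second displacement is at a carbon flanked by two ortho substituents. Ruthenium is stoichiometric, and complexation and decomplexation add steps. Above all, A3 still contains three penta-oxygenated rings and two hindered B-type junctions for which this plan offers no construction.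
- Comparison: structurally it solves only the ring B carbon and needs a ring C phenol made some other way, whereas the chosen key step makes ring C and the hindered B–C ether together. Mechanistically both avoid a classical Ullmann reaction at the hindered oxygen and stand equal. In step economy it wins for the single ring B (one pot against steps 9 to 11) and loses once demethylation, decomplexation and the synthesis of A3 are counted.

Alternative 2: The cut goes through two carbon–carbon bonds of ring A, which would be built last from acyclic pieces. Forward, NaOMe would condense the heptamer aryloxymalonate A5 with dimethyl 3-oxoglutarate A6 in two Claisen acylations to give the phloroglucinol diester A4, followed by saponification and decarboxylation.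
- In its favour: it is a classical, metal-free phloroglucinol synthesis.
- Where it is equal or better: the A–B oxygen would be introduced by O-alkylation of a phenol with a small halomalonate, which is easier than arylating the oxidisable, hindered phenol 5 in step 9. Ring A also emerges without protecting groups.
- Against it here: it spends a ring synthesis on the simplest ring and leaves the whole B-to-H heptamer, with all three hindered junctions, untouched. The malonate is deprotonated by methoxide and is then a poor acyl donor, while A6 self-condenses. Strong base, ester hydrolysis and decarboxylation would be run late on a precious, air-sensitive triphenol.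
- Comparison: structurally it addresses ring A only, which costs two building-block steps and one coupling in the chosen plan. Mechanistically it is sound but kinetically unfavourable for an α-aryloxy malonate. It needs at least three operations (alkylation, condensation, decarboxylation) against one coupling, so there is no gain in steps.

Alternative 3: The cut is a functional-group change at four carbons: the C4 hydroxyls of rings C, E, G and H would come from formyl groups that first serve as para-activators for SNAr etherification. Forward, mCPBA would turn the four aldehydes of A8 into formates by Baeyer–Villiger (Dakin) oxidation, and methanolysis would give A7.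
- In its favour: each formyl does double duty, ether formation is metal-free, and four oxidations occur in one operation.
- Where it is equal or better: the oxidation is the same reaction relied on in steps 2 and 4, so at that level it is the equal of the chosen chemistry. If the SNAr steps were feasible, the count per ring would be lower than the six operations per B–C unit here, and it would be the better plan on step economy.
- Against it here: the SNAr reactions needed to assemble A8 would have to occur on rings with two or three alkoxy donors, with the formyl twisted out of conjugation by two ortho benzyloxy groups, at a carbon ortho to another ether, and with a di-ortho-substituted phenoxide. That is exactly the hindered junction, with no activation left. Four electron-rich rings must also face the peracid at once.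
- Comparison: structurally it solves the oxygenation pattern but not the hindered ether, which the chosen plan forms on an sp carbon where hindrance is irrelevant. Mechanistically addition–elimination needs an acceptor that ring C cannot accommodate, while the electrocyclic route needs none. Its step economy is potentially better, but the assembly of A8 is unsecured.

Key step: step 14

Remark 1: 23 is built as the (Z)-enol ether, because an (E)-2-aryloxyvinyl-lithium (lithium anti to the aryloxy group) is expected to fragment to acetylene and phenoxide. The (Z) geometry comes from syn semi-hydrogenation and is erased in step 14; 23 and 26 are isomers (C73H70O11Si) and map atom for atom onto ring C.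

Remark 2: 21 to 23 and 25, and their homologues 31 to 33, 35, 41 to 43 and 45, are racemic at one carbon that is destroyed on aromatisation.

Remark 3: 1 (phloroglucinol tribenzyl ether) is taken as a commercial compound, so ring A enters with its three benzyl ethers in place.

## Route

Step 1
Reactants: 1 1,3,5-tris(benzyloxy)benzene
Product: 3 2,4,6-tris(benzyloxy)benzaldehyde, via aryl iminium salt 2 (not isolated)
Conditions: POCl3 (1.2 equiv), DMF, 0 °C to rt; then aq. NaOAc, rt
Reagents that add atoms: N,N-dimethylformamide CN(C)C=O; water O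
Why: Vilsmeier–Haack formylation; the chloroiminium ion from DMF and POCl3 attacks a ring carbon activated by three alkoxy groups (all three ring CH positions are equivalent), and the iminium group of 2 deactivates the ring against a second substitution. Buffered hydrolysis then frees the aldehyde, its oxygen coming from water, without acid strong enough to cleave benzyl ethers.

Step 2
Reactants: 3 2,4,6-tris(benzyloxy)benzaldehyde
Product: 5 2,4,6-tris(benzyloxy)phenol, via aryl formate 4 (not isolated)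
Conditions: mCPBA, NaHCO3, CH2Cl2, 0 °C to rt; aq. Na2S2O3 wash; K2CO3 (cat.), MeOH, rt
Reagents that add atoms: meta-chloroperoxybenzoic acid (mCPBA) OOC(=O)c1cccc(Cl)c1
Why: Dakin-type Baeyer–Villiger oxidation in which the electron-rich di-ortho-alkoxy aryl group migrates in preference to hydride; the formate is methanolysed only after the peracid is destroyed, so the oxidisable phenol never meets the oxidant.

Step 3
Reactants: 6 2,6-dihydroxybenzaldehyde; 7 benzyl bromide
Product: 8 2,6-bis(benzyloxy)benzaldehyde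
Conditions: 7 (2.4 equiv), K2CO3, DMF, 60 °C
Reagents that add atoms: none
Why: Williamson ether synthesis on both chelated ortho hydroxyls.

Step 4
Reactants: 8 2,6-bis(benzyloxy)benzaldehyde
Product: 10 2,6-bis(benzyloxy)phenol, via aryl formate 9 (not isolated)
Conditions: mCPBA, NaHCO3, CH2Cl2, 0 °C to rt; aq. Na2S2O3 wash; K2CO3 (cat.), MeOH, rt
Reagents that add atoms: meta-chloroperoxybenzoic acid (mCPBA) OOC(=O)c1cccc(Cl)c1
Why: Dakin-type Baeyer–Villiger oxidation as in step 2; aryl migration is favoured by the two ortho alkoxy groups.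

Step 5
Reactants: 10 2,6-bis(benzyloxy)phenol
Product: 11 2,6-bis(benzyloxy)-4-bromophenol
Conditions: NBS, CH2Cl2, −40 °C to 0 °C
Reagents that add atoms: N-bromosuccinimide BrN1C(=O)CCC1=O
Why: Electrophilic aromatic bromination; the free hydroxyl is the strongest donor, its ortho positions are occupied, so the para carbon should be attacked, and low temperature disfavours attack ortho to a benzyloxy group.

Step 6
Reactants: 11 2,6-bis(benzyloxy)-4-bromophenol
Product: 12 2-(allyloxy)-1,3-bis(benzyloxy)-5-bromobenzene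
Conditions: allyl bromide, K2CO3, DMF, rt
Reagents that add atoms: allyl bromide C=CCBr
Why: Williamson ether synthesis; the allyl group masks the future ring B, D or F C4 oxygen, is inert to copper and carbonate, and is removable by zerovalent palladium without touching benzyl or silyl ethers.

Step 7
Reactants: 11 2,6-bis(benzyloxy)-4-bromophenol; 7 benzyl bromide
Product: 13 1,2,3-tris(benzyloxy)-5-bromobenzene
Conditions: 7, K2CO3, DMF, rt
Reagents that add atoms: none
Why: Williamson ether synthesis giving the ring H cap.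

Step 8
Reactants: 14 squaric acid
Product: 15 dibenzyl squarate (3,4-bis(benzyloxy)cyclobut-3-ene-1,2-dione)
Conditions: BnOH (excess), toluene, reflux, Dean–Stark trap
Reagents that add atoms: benzyl alcohol OCc1ccccc1
Why: Azeotropic esterification of a vinylogous diacid that is acidic enough to catalyse its own esterification; benzyl esters are chosen so that the two squarate oxygens end as hydrogenolysable ethers on ring C.

Step 9
Reactants: 5 2,4,6-tris(benzyloxy)phenol; 12 2-(allyloxy)-1,3-bis(benzyloxy)-5-bromobenzene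
Product: 16 A-B dimer allyl ether
Conditions: (CuOTf)2·PhMe (10 mol%), Cs2CO3, 1-naphthoic acid, EtOAc (cat.), toluene, 110 °C, Ar; 12 in excess
Reagents that add atoms: none
Why: Ullmann-type diaryl ether synthesis with monovalent copper; the doubly ortho-substituted phenoxide is tolerated because the bromide carbon of 12 has two ortho hydrogens.

Step 10
Reactants: 16 A-B dimer allyl ether
Product: 17 A-B dimer phenol
Conditions: Pd(PPh3)4 (5 mol%), morpholine, THF, rt
Reagents that add atoms: none
Why: Tsuji–Trost deallylation: zerovalent palladium ionises the allyl aryl ether and morpholine captures the π-allyl fragment; benzyl and diaryl ethers are inert.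

Step 11
Reactants: 17 A-B dimer phenol; 18 trichloroethylene
Product: 19 A-B dimer (E)-1,2-dichlorovinyl ether
Conditions: KH, THF, 0 °C; then 18, −50 °C to rt
Reagents that add atoms: none
Why: Greene ynol ether protocol: the phenoxide eliminates HCl from 18 and adds anti to the resulting dichloroacetylene, so the hindered C–O bond is made at an sp carbon where the flanking benzyloxy groups do not interfere.

Step 12
Reactants: 19 A-B dimer (E)-1,2-dichlorovinyl ether; 15 dibenzyl squarate
Product: 22 A-B dimer alkynyl cyclobutenone silyl ether (racemic), via lithium aryloxyacetylide 20 (not isolated), via lithium alkoxide 21 (not isolated)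
Conditions: n-BuLi (2.05 equiv), THF, −78 °C; cannulated into 15 (1.2 equiv), THF, −78 °C; TBSOTf, −78 to −30 °C; NaHCO3 quench
Reagents that add atoms: tert-butyldimethylsilyl triflate (TBSOTf) CC(C)(C)[Si](C)(C)OS(=O)(=O)C(F)(F)F
Why: n-BuLi removes the vinylic hydrogen, LiCl is lost and chlorine–lithium exchange gives acetylide 20, which adds 1,2 to one carbonyl of the symmetric squarate; the tertiary alkoxide 21 is silylated in situ, and the new quaternary carbon is racemic and is erased in step 14.

Step 13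
Reactants: 22 A-B dimer alkynyl cyclobutenone silyl ether
Product: 23 A-B dimer (Z)-vinyl cyclobutenone silyl ether (racemic)
Conditions: H2 (1 atm), Pd/CaCO3 poisoned with Pb(OAc)2, quinoline, EtOAc, rt, stopped after one equivalent
Reagents that add atoms: none
Why: Lindlar semi-hydrogenation of an ynol ether; syn delivery of hydrogen gives the (Z)-enol ether, and the poisoned catalyst should leave benzyl ethers, the tetrasubstituted ring double bond and the ketone alone.

Step 14
Reactants: 23 A-B dimer (Z)-vinyl cyclobutenone silyl ether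
Product: 26 A-to-C trimer phenol (ring C: C2-OH free; C5-O-SiMe2tBu), via dienylketene 24 (not isolated), via cyclohexadienone 25 (not isolated)
Conditions: toluene (0.01 M, degassed), 110 °C, Ar
Reagents that add atoms: none
Why: This is the Moore–Liebeskind ring expansion of a squarate-derived 4-alkenyl-4-silyloxycyclobutenone. Thermal conrotatory 4π opening of the C1–C4 bond sends the silyloxy donor outward and the vinyl ether inward, giving the (Z)-dienylketene 24. A disrotatory 6π electrocyclisation then joins the ketene carbon to the aryloxy-bearing vinyl carbon, which is the ring C C2–C1 bond, and closes the six-membered ring as cyclohexa-2,4-dienone 25. Enolisation, driven by aromatisation, gives phenol 26; no stereocentre is formed, and the racemic quaternary carbon and the enol ether geometry are both erased. The inward rotation of the vinyl group is secured by the silyloxy donor, and a ketene formed in the other sense cannot cyclise and simply recloses. The two para oxygens are told apart because the carbinol oxygen stays silylated (C5) while the ketene oxygen emerges as the only free hydroxyl (C2). The (Z)-aryloxy group must turn toward the ketene carbon, which has no inward substituent of its own, so closure should still outrun reclosure. Benzyl, diaryl and aryl silyl ethers are stable in neutral toluene at this temperature.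

Step 15
Reactants: 26 A-to-C trimer phenol; 12 2-(allyloxy)-1,3-bis(benzyloxy)-5-bromobenzene
Product: 27 A-to-D tetramer allyl ether
Conditions: (CuOTf)2·PhMe (10 mol%), Cs2CO3, 1-naphthoic acid, EtOAc (cat.), toluene, 110 °C, Ar; 12 in excess
Reagents that add atoms: none
Why: Ullmann-type etherification with monovalent copper as in step 9; the apolar medium keeps carbonate out of solution so that the aryl silyl ether should survive, and only the C2 oxygen is free to react.

Step 16
Reactants: 27 A-to-D tetramer allyl ether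
Product: 28 A-to-D tetramer phenol
Conditions: Pd(PPh3)4 (5 mol%), morpholine, THF, rt
Reagents that add atoms: none
Why: Tsuji–Trost deallylation as in step 10; the aryl silyl ether is inert to morpholine at rt.

Step 17
Reactants: 28 A-to-D tetramer phenol; 18 trichloroethylene
Product: 29 A-to-D tetramer (E)-1,2-dichlorovinyl ether
Conditions: KH, THF, 0 °C; then 18, −50 °C to rt
Reagents that add atoms: none
Why: Greene ynol ether protocol as in step 11; the hindered ring D phenoxide adds to dichloroacetylene.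

Step 18
Reactants: 29 A-to-D tetramer (E)-1,2-dichlorovinyl ether; 15 dibenzyl squarate
Product: 32 A-to-D tetramer alkynyl cyclobutenone silyl ether (racemic), via lithium aryloxyacetylide 30 (not isolated), via lithium alkoxide 31 (not isolated)
Conditions: n-BuLi (2.05 equiv), THF, −78 °C; cannulated into 15 (1.2 equiv), THF, −78 °C; TBSOTf, −78 to −30 °C; NaHCO3 quench
Reagents that add atoms: tert-butyldimethylsilyl triflate (TBSOTf) CC(C)(C)[Si](C)(C)OS(=O)(=O)C(F)(F)F
Why: Elimination, chlorine–lithium exchange, 1,2-addition to the squarate and in situ silylation as in step 12; the aryl silyl ether of ring C is inert to n-BuLi at −78 °C.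

Step 19
Reactants: 32 A-to-D tetramer alkynyl cyclobutenone silyl ether
Product: 33 A-to-D tetramer (Z)-vinyl cyclobutenone silyl ether (racemic)
Conditions: H2 (1 atm), Pd/CaCO3 poisoned with Pb(OAc)2, quinoline, EtOAc, rt, stopped after one equivalent
Reagents that add atoms: none
Why: Lindlar semi-hydrogenation as in step 13, with syn addition giving the (Z)-enol ether.

Step 20
Reactants: 33 A-to-D tetramer (Z)-vinyl cyclobutenone silyl ether
Product: 36 A-to-E pentamer phenol (ring E: C2-OH free; C5-O-SiMe2tBu), via dienylketene 34 (not isolated), via cyclohexadienone 35 (not isolated)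
Conditions: toluene (0.01 M, degassed), 110 °C, Ar
Reagents that add atoms: none
Why: Moore–Liebeskind ring expansion as in step 14 (conrotatory 4π opening with the silyloxy group outward, 6π electrocyclisation, enolisation), now closing ring E.

Step 21
Reactants: 36 A-to-E pentamer phenol; 12 2-(allyloxy)-1,3-bis(benzyloxy)-5-bromobenzene
Product: 37 A-to-F hexamer allyl ether
Conditions: (CuOTf)2·PhMe (10 mol%), Cs2CO3, 1-naphthoic acid, EtOAc (cat.), toluene, 110 °C, Ar; 12 in excess
Reagents that add atoms: none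
Why: Ullmann-type etherification with monovalent copper as in steps 9 and 15.

Step 22
Reactants: 37 A-to-F hexamer allyl ether
Product: 38 A-to-F hexamer phenol
Conditions: Pd(PPh3)4 (5 mol%), morpholine, THF, rt
Reagents that add atoms: none
Why: Tsuji–Trost deallylation as in step 10.

Step 23
Reactants: 38 A-to-F hexamer phenol; 18 trichloroethylene
Product: 39 A-to-F hexamer (E)-1,2-dichlorovinyl ether
Conditions: KH, THF, 0 °C; then 18, −50 °C to rt
Reagents that add atoms: none
Why: Greene ynol ether protocol as in step 11.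

Step 24
Reactants: 39 A-to-F hexamer (E)-1,2-dichlorovinyl ether; 15 dibenzyl squarate
Product: 42 A-to-F hexamer alkynyl cyclobutenone silyl ether (racemic), via lithium aryloxyacetylide 40 (not isolated), via lithium alkoxide 41 (not isolated)
Conditions: n-BuLi (2.05 equiv), THF, −78 °C; cannulated into 15 (1.2 equiv), THF, −78 °C; TBSOTf, −78 to −30 °C; NaHCO3 quench
Reagents that add atoms: tert-butyldimethylsilyl triflate (TBSOTf) CC(C)(C)[Si](C)(C)OS(=O)(=O)C(F)(F)F
Why: Acetylide formation, 1,2-addition to the squarate and in situ silylation as in step 12.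

Step 25
Reactants: 42 A-to-F hexamer alkynyl cyclobutenone silyl ether
Product: 43 A-to-F hexamer (Z)-vinyl cyclobutenone silyl ether (racemic)
Conditions: H2 (1 atm), Pd/CaCO3 poisoned with Pb(OAc)2, quinoline, EtOAc, rt, stopped after one equivalent
Reagents that add atoms: none
Why: Lindlar semi-hydrogenation as in step 13.

Step 26
Reactants: 43 A-to-F hexamer (Z)-vinyl cyclobutenone silyl ether
Product: 46 A-to-G heptamer phenol (ring G: C2-OH free; C5-O-SiMe2tBu), via dienylketene 44 (not isolated), via cyclohexadienone 45 (not isolated)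
Conditions: toluene (0.01 M, degassed), 110 °C, Ar
Reagents that add atoms: none
Why: Moore–Liebeskind ring expansion as in step 14, now closing ring G.

Step 27
Reactants: 46 A-to-G heptamer phenol; 13 1,2,3-tris(benzyloxy)-5-bromobenzene
Product: 47 protected octamer (eighteen benzyl ethers; three silyl ethers)
Conditions: (CuOTf)2·PhMe (10 mol%), Cs2CO3, 1-naphthoic acid, EtOAc (cat.), toluene, 110 °C, Ar; 13 in excess
Reagents that add atoms: none
Why: Ullmann-type etherification with monovalent copper as in step 9, now with the ring H cap.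

Step 28
Reactants: 47 protected octamer
Product: 48 octamer triphenol (eighteen benzyl ethers)
Conditions: Bu4NF, AcOH, THF, 0 °C to rt, Ar
Reagents that add atoms: none
Why: Fluoride cleaves the three aryl Si–O bonds; acetic acid keeps the liberated phenoxides protonated so that the electron-rich phenols are not exposed to base.

Step 29
Reactants: 48 octamer triphenol
Product: 49 target octamer CNP0206369.0
Conditions: H2 (1 atm), Pd(OH)2/C, THF/MeOH, rt; filtration under Ar
Reagents that add atoms: none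
Why: Heterogeneous hydrogenolysis of eighteen aryl benzyl ethers under neutral conditions; diaryl ethers are inert, no stereocentre is at stake, and the polyphenol is released only here with air excluded.

## Compound list

1 | 1,3,5-tris(benzyloxy)benzene (phloroglucinol tribenzyl ether) | c9ccccc9COc1cc(OCc9ccccc9)cc(OCc9ccccc9)c1 | starting material
2 | N,N-dimethyl[2,4,6-tris(benzyloxy)benzylidene]ammonium chloride (not isolated) | C[N+](C)=Cc1c(OCc9ccccc9)cc(OCc9ccccc9)cc1OCc9ccccc9.[Cl-] | intermediate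
3 | 2,4,6-tris(benzyloxy)benzaldehyde | O=Cc1c(OCc9ccccc9)cc(OCc9ccccc9)cc1OCc9ccccc9 | intermediate
4 | 2,4,6-tris(benzyloxy)phenyl formate (not isolated) | O=COc1c(OCc9ccccc9)cc(OCc9ccccc9)cc1OCc9ccccc9 | intermediate
5 | 2,4,6-tris(benzyloxy)phenol (ring A block) | Oc1c(OCc9ccccc9)cc(OCc9ccccc9)cc1OCc9ccccc9 | intermediate
6 | 2,6-dihydroxybenzaldehyde | O=Cc1c(O)cccc1O | starting material
7 | benzyl bromide | BrCc1ccccc1 | starting material
8 | 2,6-bis(benzyloxy)benzaldehyde | O=Cc1c(OCc9ccccc9)cccc1OCc9ccccc9 | intermediate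
9 | 2,6-bis(benzyloxy)phenyl formate (not isolated) | O=COc1c(OCc9ccccc9)cccc1OCc9ccccc9 | intermediate
10 | 2,6-bis(benzyloxy)phenol | Oc1c(OCc9ccccc9)cccc1OCc9ccccc9 | intermediate
11 | 2,6-bis(benzyloxy)-4-bromophenol | Oc1c(OCc9ccccc9)cc(Br)cc1OCc9ccccc9 | intermediate
12 | 2-(allyloxy)-1,3-bis(benzyloxy)-5-bromobenzene (block for rings B, D, F) | C=CCOc1c(OCc9ccccc9)cc(Br)cc1OCc9ccccc9 | intermediate
13 | 1,2,3-tris(benzyloxy)-5-bromobenzene (ring H block) | Brc1cc(OCc9ccccc9)c(OCc9ccccc9)c(OCc9ccccc9)c1 | intermediate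
14 | squaric acid | OC1=C(O)C(=O)C1=O | starting material
15 | dibenzyl squarate, 3,4-bis(benzyloxy)cyclobut-3-ene-1,2-dione | O=C1C(=O)C(OCc9ccccc9)=C1OCc9ccccc9 | intermediate
16 | A-B dimer allyl ether, 2-(allyloxy)-1,3-bis(benzyloxy)-5-[2,4,6-tris(benzyloxy)phenoxy]benzene | c9ccccc9COc1cc(OCc9ccccc9)c(Oc2cc(OCc9ccccc9)c(OCC=C)c(OCc9ccccc9)c2)c(OCc9ccccc9)c1 | intermediate
17 | A-B dimer phenol, 2,6-bis(benzyloxy)-4-[2,4,6-tris(benzyloxy)phenoxy]phenol | c9ccccc9COc1cc(OCc9ccccc9)c(Oc2cc(OCc9ccccc9)c(O)c(OCc9ccccc9)c2)c(OCc9ccccc9)c1 | intermediate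
18 | trichloroethylene | ClC=C(Cl)Cl | starting material
19 | A-B dimer (E)-1,2-dichlorovinyl ether (17 with the ring B C4 oxygen carrying CCl=CHCl, the two chlorines trans) | c9ccccc9COc1cc(OCc9ccccc9)c(Oc2cc(OCc9ccccc9)c(O/C(Cl)=C\Cl)c(OCc9ccccc9)c2)c(OCc9ccccc9)c1 | intermediate
20 | lithium aryloxyacetylide of the A-B dimer (not isolated) | c9ccccc9COc1cc(OCc9ccccc9)c(Oc2cc(OCc9ccccc9)c(OC#C[Li])c(OCc9ccccc9)c2)c(OCc9ccccc9)c1 | intermediate
21 | lithium alkoxide of the squarate adduct, racemic (not isolated) | c9ccccc9COc1cc(OCc9ccccc9)c(Oc2cc(OCc9ccccc9)c(OC#CC3(O[Li])C(OCc9ccccc9)=C(OCc9ccccc9)C3=O)c(OCc9ccccc9)c2)c(OCc9ccccc9)c1 | intermediate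
22 | 2,3-bis(benzyloxy)-4-(tert-butyldimethylsilyloxy)-4-(aryloxyethynyl)cyclobut-2-en-1-one, aryl = ring B of the A-B dimer, racemic | c9ccccc9COc1cc(OCc9ccccc9)c(Oc2cc(OCc9ccccc9)c(OC#CC3(O[Si](C)(C)C(C)(C)C)C(OCc9ccccc9)=C(OCc9ccccc9)C3=O)c(OCc9ccccc9)c2)c(OCc9ccccc9)c1 | intermediate
23 | 2,3-bis(benzyloxy)-4-(tert-butyldimethylsilyloxy)-4-[(Z)-2-aryloxyvinyl]cyclobut-2-en-1-one, aryl = ring B of the A-B dimer, racemic (key-step precursor) | c9ccccc9COc1cc(OCc9ccccc9)c(Oc2cc(OCc9ccccc9)c(O/C=C\C3(O[Si](C)(C)C(C)(C)C)C(OCc9ccccc9)=C(OCc9ccccc9)C3=O)c(OCc9ccccc9)c2)c(OCc9ccccc9)c1 | intermediate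
24 | (Z)-dienylketene from 23, vinyl group cis to the ketene (not isolated) | c9ccccc9COc1cc(OCc9ccccc9)c(Oc2cc(OCc9ccccc9)c(O/C=C\C(O[Si](C)(C)C(C)(C)C)=C(OCc9ccccc9)/C(OCc9ccccc9)=C=O)c(OCc9ccccc9)c2)c(OCc9ccccc9)c1 | intermediate
25 | 6-aryloxy-2,3-bis(benzyloxy)-4-(tert-butyldimethylsilyloxy)cyclohexa-2,4-dien-1-one, racemic (not isolated) | c9ccccc9COc1cc(OCc9ccccc9)c(Oc2cc(OCc9ccccc9)c(OC3C=C(O[Si](C)(C)C(C)(C)C)C(OCc9ccccc9)=C(OCc9ccccc9)C3=O)c(OCc9ccccc9)c2)c(OCc9ccccc9)c1 | intermediate
26 | A-to-C trimer phenol; ring C: C1 ether to ring B, C2 free OH, C3 and C4 benzyloxy, C5 silyloxy, C6 H (key-step product) | c9ccccc9COc1cc(OCc9ccccc9)c(Oc2cc(OCc9ccccc9)c(Oc3cc(O[Si](C)(C)C(C)(C)C)c(OCc9ccccc9)c(OCc9ccccc9)c3O)c(OCc9ccccc9)c2)c(OCc9ccccc9)c1 | intermediate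
27 | A-to-D tetramer allyl ether; 26 with a 4-(allyloxy)-3,5-bis(benzyloxy)phenyl group on the ring C C2 oxygen | c9ccccc9COc1cc(OCc9ccccc9)c(Oc2cc(OCc9ccccc9)c(Oc3cc(O[Si](C)(C)C(C)(C)C)c(OCc9ccccc9)c(OCc9ccccc9)c3Oc4cc(OCc9ccccc9)c(OCC=C)c(OCc9ccccc9)c4)c(OCc9ccccc9)c2)c(OCc9ccccc9)c1 | intermediate
28 | A-to-D tetramer phenol (ring D C4-OH free) | c9ccccc9COc1cc(OCc9ccccc9)c(Oc2cc(OCc9ccccc9)c(Oc3cc(O[Si](C)(C)C(C)(C)C)c(OCc9ccccc9)c(OCc9ccccc9)c3Oc4cc(OCc9ccccc9)c(O)c(OCc9ccccc9)c4)c(OCc9ccccc9)c2)c(OCc9ccccc9)c1 | intermediate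
29 | A-to-D tetramer (E)-1,2-dichlorovinyl ether | c9ccccc9COc1cc(OCc9ccccc9)c(Oc2cc(OCc9ccccc9)c(Oc3cc(O[Si](C)(C)C(C)(C)C)c(OCc9ccccc9)c(OCc9ccccc9)c3Oc4cc(OCc9ccccc9)c(O/C(Cl)=C\Cl)c(OCc9ccccc9)c4)c(OCc9ccccc9)c2)c(OCc9ccccc9)c1 | intermediate
30 | lithium aryloxyacetylide of the tetramer (not isolated) | c9ccccc9COc1cc(OCc9ccccc9)c(Oc2cc(OCc9ccccc9)c(Oc3cc(O[Si](C)(C)C(C)(C)C)c(OCc9ccccc9)c(OCc9ccccc9)c3Oc4cc(OCc9ccccc9)c(OC#C[Li])c(OCc9ccccc9)c4)c(OCc9ccccc9)c2)c(OCc9ccccc9)c1 | intermediate
31 | lithium alkoxide of the tetramer squarate adduct, racemic (not isolated) | c9ccccc9COc1cc(OCc9ccccc9)c(Oc2cc(OCc9ccccc9)c(Oc3cc(O[Si](C)(C)C(C)(C)C)c(OCc9ccccc9)c(OCc9ccccc9)c3Oc4cc(OCc9ccccc9)c(OC#CC5(O[Li])C(OCc9ccccc9)=C(OCc9ccccc9)C5=O)c(OCc9ccccc9)c4)c(OCc9ccccc9)c2)c(OCc9ccccc9)c1 | intermediate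
32 | tetramer 4-(aryloxyethynyl)-4-silyloxy-2,3-bis(benzyloxy)cyclobutenone, racemic | c9ccccc9COc1cc(OCc9ccccc9)c(Oc2cc(OCc9ccccc9)c(Oc3cc(O[Si](C)(C)C(C)(C)C)c(OCc9ccccc9)c(OCc9ccccc9)c3Oc4cc(OCc9ccccc9)c(OC#CC5(O[Si](C)(C)C(C)(C)C)C(OCc9ccccc9)=C(OCc9ccccc9)C5=O)c(OCc9ccccc9)c4)c(OCc9ccccc9)c2)c(OCc9ccccc9)c1 | intermediate
33 | tetramer 4-[(Z)-2-aryloxyvinyl]-4-silyloxy-2,3-bis(benzyloxy)cyclobutenone, racemic | c9ccccc9COc1cc(OCc9ccccc9)c(Oc2cc(OCc9ccccc9)c(Oc3cc(O[Si](C)(C)C(C)(C)C)c(OCc9ccccc9)c(OCc9ccccc9)c3Oc4cc(OCc9ccccc9)c(O/C=C\C5(O[Si](C)(C)C(C)(C)C)C(OCc9ccccc9)=C(OCc9ccccc9)C5=O)c(OCc9ccccc9)c4)c(OCc9ccccc9)c2)c(OCc9ccccc9)c1 | intermediate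
34 | (Z)-dienylketene from 33 (not isolated) | c9ccccc9COc1cc(OCc9ccccc9)c(Oc2cc(OCc9ccccc9)c(Oc3cc(O[Si](C)(C)C(C)(C)C)c(OCc9ccccc9)c(OCc9ccccc9)c3Oc4cc(OCc9ccccc9)c(O/C=C\C(O[Si](C)(C)C(C)(C)C)=C(OCc9ccccc9)/C(OCc9ccccc9)=C=O)c(OCc9ccccc9)c4)c(OCc9ccccc9)c2)c(OCc9ccccc9)c1 | intermediate
35 | cyclohexa-2,4-dienone from 34, racemic (not isolated) | c9ccccc9COc1cc(OCc9ccccc9)c(Oc2cc(OCc9ccccc9)c(Oc3cc(O[Si](C)(C)C(C)(C)C)c(OCc9ccccc9)c(OCc9ccccc9)c3Oc4cc(OCc9ccccc9)c(OC5C=C(O[Si](C)(C)C(C)(C)C)C(OCc9ccccc9)=C(OCc9ccccc9)C5=O)c(OCc9ccccc9)c4)c(OCc9ccccc9)c2)c(OCc9ccccc9)c1 | intermediate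
36 | A-to-E pentamer phenol (ring E substituted like ring C of 26; C2-OH free) | c9ccccc9COc1cc(OCc9ccccc9)c(Oc2cc(OCc9ccccc9)c(Oc3cc(O[Si](C)(C)C(C)(C)C)c(OCc9ccccc9)c(OCc9ccccc9)c3Oc4cc(OCc9ccccc9)c(Oc5cc(O[Si](C)(C)C(C)(C)C)c(OCc9ccccc9)c(OCc9ccccc9)c5O)c(OCc9ccccc9)c4)c(OCc9ccccc9)c2)c(OCc9ccccc9)c1 | intermediate
37 | A-to-F hexamer allyl ether | c9ccccc9COc1cc(OCc9ccccc9)c(Oc2cc(OCc9ccccc9)c(Oc3cc(O[Si](C)(C)C(C)(C)C)c(OCc9ccccc9)c(OCc9ccccc9)c3Oc4cc(OCc9ccccc9)c(Oc5cc(O[Si](C)(C)C(C)(C)C)c(OCc9ccccc9)c(OCc9ccccc9)c5Oc6cc(OCc9ccccc9)c(OCC=C)c(OCc9ccccc9)c6)c(OCc9ccccc9)c4)c(OCc9ccccc9)c2)c(OCc9ccccc9)c1 | intermediate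
38 | A-to-F hexamer phenol (ring F C4-OH free) | c9ccccc9COc1cc(OCc9ccccc9)c(Oc2cc(OCc9ccccc9)c(Oc3cc(O[Si](C)(C)C(C)(C)C)c(OCc9ccccc9)c(OCc9ccccc9)c3Oc4cc(OCc9ccccc9)c(Oc5cc(O[Si](C)(C)C(C)(C)C)c(OCc9ccccc9)c(OCc9ccccc9)c5Oc6cc(OCc9ccccc9)c(O)c(OCc9ccccc9)c6)c(OCc9ccccc9)c4)c(OCc9ccccc9)c2)c(OCc9ccccc9)c1 | intermediate
39 | A-to-F hexamer (E)-1,2-dichlorovinyl ether | c9ccccc9COc1cc(OCc9ccccc9)c(Oc2cc(OCc9ccccc9)c(Oc3cc(O[Si](C)(C)C(C)(C)C)c(OCc9ccccc9)c(OCc9ccccc9)c3Oc4cc(OCc9ccccc9)c(Oc5cc(O[Si](C)(C)C(C)(C)C)c(OCc9ccccc9)c(OCc9ccccc9)c5Oc6cc(OCc9ccccc9)c(O/C(Cl)=C\Cl)c(OCc9ccccc9)c6)c(OCc9ccccc9)c4)c(OCc9ccccc9)c2)c(OCc9ccccc9)c1 | intermediate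
40 | lithium aryloxyacetylide of the hexamer (not isolated) | c9ccccc9COc1cc(OCc9ccccc9)c(Oc2cc(OCc9ccccc9)c(Oc3cc(O[Si](C)(C)C(C)(C)C)c(OCc9ccccc9)c(OCc9ccccc9)c3Oc4cc(OCc9ccccc9)c(Oc5cc(O[Si](C)(C)C(C)(C)C)c(OCc9ccccc9)c(OCc9ccccc9)c5Oc6cc(OCc9ccccc9)c(OC#C[Li])c(OCc9ccccc9)c6)c(OCc9ccccc9)c4)c(OCc9ccccc9)c2)c(OCc9ccccc9)c1 | intermediate
41 | lithium alkoxide of the hexamer squarate adduct, racemic (not isolated) | c9ccccc9COc1cc(OCc9ccccc9)c(Oc2cc(OCc9ccccc9)c(Oc3cc(O[Si](C)(C)C(C)(C)C)c(OCc9ccccc9)c(OCc9ccccc9)c3Oc4cc(OCc9ccccc9)c(Oc5cc(O[Si](C)(C)C(C)(C)C)c(OCc9ccccc9)c(OCc9ccccc9)c5Oc6cc(OCc9ccccc9)c(OC#CC7(O[Li])C(OCc9ccccc9)=C(OCc9ccccc9)C7=O)c(OCc9ccccc9)c6)c(OCc9ccccc9)c4)c(OCc9ccccc9)c2)c(OCc9ccccc9)c1 | intermediate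
42 | hexamer 4-(aryloxyethynyl)-4-silyloxy-2,3-bis(benzyloxy)cyclobutenone, racemic | c9ccccc9COc1cc(OCc9ccccc9)c(Oc2cc(OCc9ccccc9)c(Oc3cc(O[Si](C)(C)C(C)(C)C)c(OCc9ccccc9)c(OCc9ccccc9)c3Oc4cc(OCc9ccccc9)c(Oc5cc(O[Si](C)(C)C(C)(C)C)c(OCc9ccccc9)c(OCc9ccccc9)c5Oc6cc(OCc9ccccc9)c(OC#CC7(O[Si](C)(C)C(C)(C)C)C(OCc9ccccc9)=C(OCc9ccccc9)C7=O)c(OCc9ccccc9)c6)c(OCc9ccccc9)c4)c(OCc9ccccc9)c2)c(OCc9ccccc9)c1 | intermediate
43 | hexamer 4-[(Z)-2-aryloxyvinyl]-4-silyloxy-2,3-bis(benzyloxy)cyclobutenone, racemic | c9ccccc9COc1cc(OCc9ccccc9)c(Oc2cc(OCc9ccccc9)c(Oc3cc(O[Si](C)(C)C(C)(C)C)c(OCc9ccccc9)c(OCc9ccccc9)c3Oc4cc(OCc9ccccc9)c(Oc5cc(O[Si](C)(C)C(C)(C)C)c(OCc9ccccc9)c(OCc9ccccc9)c5Oc6cc(OCc9ccccc9)c(O/C=C\C7(O[Si](C)(C)C(C)(C)C)C(OCc9ccccc9)=C(OCc9ccccc9)C7=O)c(OCc9ccccc9)c6)c(OCc9ccccc9)c4)c(OCc9ccccc9)c2)c(OCc9ccccc9)c1 | intermediate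
44 | (Z)-dienylketene from 43 (not isolated) | c9ccccc9COc1cc(OCc9ccccc9)c(Oc2cc(OCc9ccccc9)c(Oc3cc(O[Si](C)(C)C(C)(C)C)c(OCc9ccccc9)c(OCc9ccccc9)c3Oc4cc(OCc9ccccc9)c(Oc5cc(O[Si](C)(C)C(C)(C)C)c(OCc9ccccc9)c(OCc9ccccc9)c5Oc6cc(OCc9ccccc9)c(O/C=C\C(O[Si](C)(C)C(C)(C)C)=C(OCc9ccccc9)/C(OCc9ccccc9)=C=O)c(OCc9ccccc9)c6)c(OCc9ccccc9)c4)c(OCc9ccccc9)c2)c(OCc9ccccc9)c1 | intermediate
45 | cyclohexa-2,4-dienone from 44, racemic (not isolated) | c9ccccc9COc1cc(OCc9ccccc9)c(Oc2cc(OCc9ccccc9)c(Oc3cc(O[Si](C)(C)C(C)(C)C)c(OCc9ccccc9)c(OCc9ccccc9)c3Oc4cc(OCc9ccccc9)c(Oc5cc(O[Si](C)(C)C(C)(C)C)c(OCc9ccccc9)c(OCc9ccccc9)c5Oc6cc(OCc9ccccc9)c(OC7C=C(O[Si](C)(C)C(C)(C)C)C(OCc9ccccc9)=C(OCc9ccccc9)C7=O)c(OCc9ccccc9)c6)c(OCc9ccccc9)c4)c(OCc9ccccc9)c2)c(OCc9ccccc9)c1 | intermediate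
46 | A-to-G heptamer phenol (ring G substituted like ring C of 26; C2-OH free) | c9ccccc9COc1cc(OCc9ccccc9)c(Oc2cc(OCc9ccccc9)c(Oc3cc(O[Si](C)(C)C(C)(C)C)c(OCc9ccccc9)c(OCc9ccccc9)c3Oc4cc(OCc9ccccc9)c(Oc5cc(O[Si](C)(C)C(C)(C)C)c(OCc9ccccc9)c(OCc9ccccc9)c5Oc6cc(OCc9ccccc9)c(Oc7cc(O[Si](C)(C)C(C)(C)C)c(OCc9ccccc9)c(OCc9ccccc9)c7O)c(OCc9ccccc9)c6)c(OCc9ccccc9)c4)c(OCc9ccccc9)c2)c(OCc9ccccc9)c1 | intermediate
47 | protected octamer: all hydroxyls of 49 benzylated except the C5 oxygens of rings C, E and G, which are tert-butyldimethylsilylated | c9ccccc9COc1cc(OCc9ccccc9)c(Oc2cc(OCc9ccccc9)c(Oc3cc(O[Si](C)(C)C(C)(C)C)c(OCc9ccccc9)c(OCc9ccccc9)c3Oc4cc(OCc9ccccc9)c(Oc5cc(O[Si](C)(C)C(C)(C)C)c(OCc9ccccc9)c(OCc9ccccc9)c5Oc6cc(OCc9ccccc9)c(Oc7cc(O[Si](C)(C)C(C)(C)C)c(OCc9ccccc9)c(OCc9ccccc9)c7Oc8cc(OCc9ccccc9)c(OCc9ccccc9)c(OCc9ccccc9)c8)c(OCc9ccccc9)c6)c(OCc9ccccc9)c4)c(OCc9ccccc9)c2)c(OCc9ccccc9)c1 | intermediate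
48 | octamer triphenol: 47 with the three silyl groups replaced by hydrogen | c9ccccc9COc1cc(OCc9ccccc9)c(Oc2cc(OCc9ccccc9)c(Oc3cc(O)c(OCc9ccccc9)c(OCc9ccccc9)c3Oc4cc(OCc9ccccc9)c(Oc5cc(O)c(OCc9ccccc9)c(OCc9ccccc9)c5Oc6cc(OCc9ccccc9)c(Oc7cc(O)c(OCc9ccccc9)c(OCc9ccccc9)c7Oc8cc(OCc9ccccc9)c(OCc9ccccc9)c(OCc9ccccc9)c8)c(OCc9ccccc9)c6)c(OCc9ccccc9)c4)c(OCc9ccccc9)c2)c(OCc9ccccc9)c1 | intermediate
49 | CNP0206369.0, the free octamer | Oc1cc(O)c(Oc2cc(O)c(Oc3cc(O)c(O)c(O)c3Oc3cc(O)c(Oc4cc(O)c(O)c(O)c4Oc4cc(O)c(Oc5cc(O)c(O)c(O)c5Oc5cc(O)c(O)c(O)c5)c(O)c4)c(O)c3)c(O)c2)c(O)c1 | target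

## Step count and least certain steps

Total step count: 29. Longest linear sequence: 25 steps (steps 3 to 6, then steps 9 to 29).

Step 14 (key step; the same holds for steps 20 and 26). The most likely failure is a slow 6π closure: the (Z)-aryloxy group has to rotate inward, toward the ketene carbon, during the disrotatory motion. A long-lived ketene would be diverted into dimers or would add traces of water. Fallback, from 23: reversible addition of thiyl radicals (catalytic PhSSPh, visible light, benzene, rt) should equilibrate the enol ether toward the less congested (E)-vinyl cyclobutenone F1, in which the aryloxy group rotates outward on closure. Heating F1 in toluene at 110 °C leads back to 26.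

Step 12 (also steps 18 and 24). The most likely failure is incomplete capture of the hindered tertiary lithium alkoxide by the silyl triflate, followed by alkoxide-triggered opening of the four-membered ring on warming. Addition of residual n-BuLi to the squarate is the second concern. Fallback, from 19 and 15: the addition is run as before but quenched at −78 °C with NH4Cl, and the alkynyl carbinol F2 is isolated. It is then silylated under non-anionic conditions (TBSOTf, 2,6-lutidine, CH2Cl2, −78 °C) and the route is rejoined at 22.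

Step 13 (also steps 19 and 25). The most likely failure is over-reduction of the electron-rich enol ether or loss of benzyl groups if the poisoning is insufficient; a stalled reduction next to the quaternary carbon is also possible. Fallback, from 19, bypassing the alkyne on the four-membered ring: n-BuLi then water gives the terminal ethynyl ether F3. Radical hydrostannylation (Bu3SnH, AIBN, 70 °C) should give mainly the (Z)-2-aryloxyvinylstannane F4. Tin–lithium exchange (n-BuLi, THF, −78 °C) gives a (Z)-2-aryloxyvinyl-lithium in which lithium is syn to the aryloxy group and coordinated by it, so anti elimination is not available. Addition to 15 and in situ TBSOTf rejoin the route at 23.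

Step 15 (also steps 21 and 27). The most likely failure is loss or intermolecular transfer of the aryl silyl group under caesium phenoxide at 110 °C, which would expose the ring C C5 oxygen to arylation. A sluggish reaction of the doubly ortho-substituted phenoxide is the second concern. Fallback, from 12 and 26: bromine–lithium exchange on 12 (n-BuLi, −78 °C), B(OiPr)3 and aqueous acid give the arylboronic acid F5. Chan–Lam–Evans oxidative etherification of 26 with F5 (Cu(OAc)2, pyridine, 4 Å sieves, air, CH2Cl2, rt) works without carbonate or heat and rejoins the route at 27.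

Step 29. The most likely failure is incomplete hydrogenolysis, because partly deprotected polyphenols adsorb on the catalyst; air oxidation of the product during filtration is the other risk. Fallback, from 48: Lewis-acid debenzylation with BCl3 and pentamethylbenzene as cation scavenger (CH2Cl2, −78 °C), followed by methanol quench under argon, leads to 49 without a new intermediate.

## Further compounds

F1 | step 14 | (E)-isomer of 23, 2,3-bis(benzyloxy)-4-(tert-butyldimethylsilyloxy)-4-[(E)-2-aryloxyvinyl]cyclobut-2-en-1-one, racemic | c9ccccc9COc1cc(OCc9ccccc9)c(Oc2cc(OCc9ccccc9)c(O/C=C/C3(O[Si](C)(C)C(C)(C)C)C(OCc9ccccc9)=C(OCc9ccccc9)C3=O)c(OCc9ccccc9)c2)c(OCc9ccccc9)c1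
F2 | step 12 | 4-(aryloxyethynyl)-2,3-bis(benzyloxy)-4-hydroxycyclobut-2-en-1-one of the A-B dimer, racemic | c9ccccc9COc1cc(OCc9ccccc9)c(Oc2cc(OCc9ccccc9)c(OC#CC3(O)C(OCc9ccccc9)=C(OCc9ccccc9)C3=O)c(OCc9ccccc9)c2)c(OCc9ccccc9)c1
F3 | step 13 | A-B dimer ethynyl ether | c9ccccc9COc1cc(OCc9ccccc9)c(Oc2cc(OCc9ccccc9)c(OC#C)c(OCc9ccccc9)c2)c(OCc9ccccc9)c1
F4 | step 13 | A-B dimer (Z)-2-(tributylstannyl)vinyl ether | c9ccccc9COc1cc(OCc9ccccc9)c(Oc2cc(OCc9ccccc9)c(O/C=C\[Sn](CCCC)(CCCC)CCCC)c(OCc9ccccc9)c2)c(OCc9ccccc9)c1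
F5 | step 15 | [4-(allyloxy)-3,5-bis(benzyloxy)phenyl]boronic acid | OB(O)c1cc(OCc9ccccc9)c(OCC=C)c(OCc9ccccc9)c1
F0 | step 29 | none | none
A1 | alternative 1 | cyclopentadienyl ruthenium hexafluorophosphate complex of the octamer at ring B (ring B dimethyl ether, other hydroxyls benzylated) | c9ccccc9COc1cc(OCc9ccccc9)c(Oc2cc(OC)c(Oc3cc(OCc9ccccc9)c(OCc9ccccc9)c(OCc9ccccc9)c3Oc3cc(OCc9ccccc9)c(Oc4cc(OCc9ccccc9)c(OCc9ccccc9)c(OCc9ccccc9)c4Oc4cc(OCc9ccccc9)c(Oc5cc(OCc9ccccc9)c(OCc9ccccc9)c(OCc9ccccc9)c5Oc5cc(OCc9ccccc9)c(OCc9ccccc9)c(OCc9ccccc9)c5)c(OCc9ccccc9)c4)c(OCc9ccccc9)c3)c(OC)c2)c(OCc9ccccc9)c1.[CH-]1C=CC=C1.[Ru+2].F[P-](F)(F)(F)(F)F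
A2 | alternative 1 | cyclopentadienyl(1,4-dichloro-2,6-dimethoxybenzene)ruthenium hexafluorophosphate | COc1cc(Cl)cc(OC)c1Cl.[CH-]1C=CC=C1.[Ru+2].F[P-](F)(F)(F)(F)F
A3 | alternative 1 | C-to-H hexamer phenol (ring C C1-OH free, other hydroxyls benzylated) | Oc3cc(OCc9ccccc9)c(OCc9ccccc9)c(OCc9ccccc9)c3Oc3cc(OCc9ccccc9)c(Oc4cc(OCc9ccccc9)c(OCc9ccccc9)c(OCc9ccccc9)c4Oc4cc(OCc9ccccc9)c(Oc5cc(OCc9ccccc9)c(OCc9ccccc9)c(OCc9ccccc9)c5Oc5cc(OCc9ccccc9)c(OCc9ccccc9)c(OCc9ccccc9)c5)c(OCc9ccccc9)c4)c(OCc9ccccc9)c3
A4 | alternative 2 | octamer with ring A as dimethyl 2,4,6-trihydroxy-5-aryloxybenzene-1,3-dicarboxylate | COC(=O)c1c(O)c(C(=O)OC)c(O)c(Oc2cc(OCc9ccccc9)c(Oc3cc(OCc9ccccc9)c(OCc9ccccc9)c(OCc9ccccc9)c3Oc3cc(OCc9ccccc9)c(Oc4cc(OCc9ccccc9)c(OCc9ccccc9)c(OCc9ccccc9)c4Oc4cc(OCc9ccccc9)c(Oc5cc(OCc9ccccc9)c(OCc9ccccc9)c(OCc9ccccc9)c5Oc5cc(OCc9ccccc9)c(OCc9ccccc9)c(OCc9ccccc9)c5)c(OCc9ccccc9)c4)c(OCc9ccccc9)c3)c(OCc9ccccc9)c2)c1O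
A5 | alternative 2 | dimethyl 2-aryloxymalonate of the B-to-H heptamer | COC(=O)C(C(=O)OC)Oc2cc(OCc9ccccc9)c(Oc3cc(OCc9ccccc9)c(OCc9ccccc9)c(OCc9ccccc9)c3Oc3cc(OCc9ccccc9)c(Oc4cc(OCc9ccccc9)c(OCc9ccccc9)c(OCc9ccccc9)c4Oc4cc(OCc9ccccc9)c(Oc5cc(OCc9ccccc9)c(OCc9ccccc9)c(OCc9ccccc9)c5Oc5cc(OCc9ccccc9)c(OCc9ccccc9)c(OCc9ccccc9)c5)c(OCc9ccccc9)c4)c(OCc9ccccc9)c3)c(OCc9ccccc9)c2
A6 | alternative 2 | dimethyl 3-oxoglutarate | COC(=O)CC(=O)CC(=O)OC
A7 | alternative 3 | octamer with free C4 hydroxyls on rings C, E, G and H, other hydroxyls benzylated | c9ccccc9COc1cc(OCc9ccccc9)c(Oc2cc(OCc9ccccc9)c(Oc3cc(OCc9ccccc9)c(O)c(OCc9ccccc9)c3Oc3cc(OCc9ccccc9)c(Oc4cc(OCc9ccccc9)c(O)c(OCc9ccccc9)c4Oc4cc(OCc9ccccc9)c(Oc5cc(OCc9ccccc9)c(O)c(OCc9ccccc9)c5Oc5cc(OCc9ccccc9)c(O)c(OCc9ccccc9)c5)c(OCc9ccccc9)c4)c(OCc9ccccc9)c3)c(OCc9ccccc9)c2)c(OCc9ccccc9)c1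
A8 | alternative 3 | tetraformyl octamer (formyl at C4 of rings C, E, G and H, other hydroxyls benzylated) | c9ccccc9COc1cc(OCc9ccccc9)c(Oc2cc(OCc9ccccc9)c(Oc3cc(OCc9ccccc9)c(C=O)c(OCc9ccccc9)c3Oc3cc(OCc9ccccc9)c(Oc4cc(OCc9ccccc9)c(C=O)c(OCc9ccccc9)c4Oc4cc(OCc9ccccc9)c(Oc5cc(OCc9ccccc9)c(C=O)c(OCc9ccccc9)c5Oc5cc(OCc9ccccc9)c(C=O)c(OCc9ccccc9)c5)c(OCc9ccccc9)c4)c(OCc9ccccc9)c3)c(OCc9ccccc9)c2)c(OCc9ccccc9)c1
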